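(The runs stem from a simulated flask with constants of no real substance.)

Do not read 2.50 equivalents of partner in the flask as a comfortable excess: in the oak run the mono adduct falls after it forms, so it takes up partner again.

| flask | starting material | partner | scavenger | remark | time |
|---|---|---|---|---|---|
| larch | 3.4 × 10⁻⁴ M | 1.25 mM | 0.75 mM | run made earlier |  |
| elm | 7.5 × 10⁻⁴ M | 1.25 mM | 0.75 mM | run made earlier |  |
| oak | 5.0 × 10⁻⁴ M | 1.9 mM | 0.75 mM | run made earlier |  |
| flask | 5.0 × 10⁻⁴ M | 1.25 mM | 0.750 mM |  | 2.0 min |

| run | time / s | starting material / % | mono adduct / % |
|---|---|---|---|
| larch | 15.0 | 44.2 | 42.5 |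
| larch | 40.0 | 15.3 | 39.0 |
| larch | 80.0 | 4.0 | 21.3 |
| larch | 120 | 1.0 | 10.0 |
| elm | 30.0 | 31.2 | 44.0 |
| elm | 60.0 | 18.3 | 40.5 |
| elm | 90.0 | 13.9 | 37.3 |
| elm | 120 | 11.6 | 34.6 |
| oak | 15.0 | 31.6 | 42.5 |
| oak | 40.0 | 8.0 | 30.4 |
| oak | 80.0 | 2.4 | 12.1 |
| oak | 120 | 0 | 5.2 |

(readings scatter by 1 percentage point)

* part of the starting material that has reacted at 2.0 min
* share of the unused partner that is free and not bound as idle adduct, at 2.0 min

- the analysis behind the earlier runs scatters by 1 percentage point, standard deviation
- the earlier runs do not show how much of partner is bound; that part of a forecast is a guess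

Set the flask beside oak, which has the same starting charge but more partner. Let S be starting material, M mono adduct and B unused partner, and count the open sites X = 2S + M. Each of the two substitutions takes one site and one partner, so if partner goes nowhere else the margin m = B − X stays constant: 0.250 mM in the flask, and 0.900 mM in oak. Take that as an assumption; the readings do not show it.

Oak's tail reads 0.765 for the selectivity factor s, the second substitution's rate constant over the first. Dividing the two rates and integrating gives, with S and M as shares of the charge, M = (S^s − S)/(1 − s). Larch's first reading, taken pseudo-first-order at its mean partner, gives k = 48.1 M⁻¹ s⁻¹.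

Now integrate the first substitution's rate, dS/dt = −kSB, with B = X + m. To get a closed form, approximate X by its starting value times S^s, with S as a share of the charge; this is right at the start and runs below the true X afterwards. In the flask, S^s falls to 9.03%, and S is that fraction raised to the power 1.31, which is 4.32%. My rough c is therefore 95.7%. Oak's wider margin gives 0.212% at 120 s, where it read 0%. The runs do not show bound partner, so fr stays a guess.

The forecast gives 96.5% (95% to 98%) and 84% (68% to 95%), noting that the "binding model is a guess".

The flask gives 96.5% and 94.9%.

    partner + bis adduct → tris adduct + released group (k = 9.30 M⁻¹ s⁻¹)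
    scavenger + released group → scavenged by-product (k = 26000 M⁻¹ s⁻¹)
    partner + released group ⇌ idle adduct, settled at all times (K = 68000 M⁻¹)
    starting material + partner → mono adduct + released group (k = 53.0 M⁻¹ s⁻¹)
    released group → by-product carried off (k = 1.90 s⁻¹)
    partner + mono adduct → bis adduct + released group (k = 37.0 M⁻¹ s⁻¹)

In the flask, the first substitution had 71% of its turnover behind it by 0.400 min, while the second was half done by 0.611 min. The scavenger's step was half done by 0.384 min, and 4.50% of the scavenger stood free at 2.00 min. The flask then also held 19.0% of tris adduct, a third use of partner, so its margin did not stay constant. Put the flask's 3.5% of starting material into the rule: it gives 17.9% of mono adduct, against 20.3% in the flask. The neighbour charged with 0.0013 M of starting material kept 31.4%, for which the rule gives 41.8%, and it held 43.5% of mono adduct.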